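## Structural features

The target is a flavone in which ring A (the benzo ring) is fused to the pyranone ring C, and ring B, a 4-hydroxyphenyl group, sits on C2 of ring C. Every carbon of ring A is substituted: 5-OH (hydrogen-bonded to the C4 carbonyl), 6-OMe, 7-OH, and at C8 a carbon–carbon bond to C2 of an N-methylpyrrolidine. That pyrrolidine C2 is the only stereocentre, of (R) configuration; it is benzylic and α to nitrogen and has no neighbouring stereocentre from which it could be relayed. The most fragile bond is the benzylic C–N bond, ortho to the 7-OH and para to the 5-OH, which can ionise to a quinone methide, so that reversible ring opening would racemise the centre and hydrogenolysis would cleave it. The three phenols, the C2=C3 enone of ring C and the 6-methyl ether, which must survive the unmasking of its two neighbours, also limit the choice of reagents. The first difficulty is that ring A needs four oxygens in a 1,2,3,5 array with the methyl ether in the middle and the correct oxygen closing ring C, since the wrong one gives the 8-methoxy isomer. The second is that a lone benzylic stereocentre must be created on a fully substituted arene, late enough that it is not lost again. The key step uses the ortho relationship of the 7-OH and C8: with a formyl group on C8 the flavone is a salicylaldehyde, so O7 can bind boron and pass a vinyl group to the iminium carbon that becomes pyrrolidine C2.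

## Logic of the disconnections

**19 ⇒ 17 (through 18).** The 4'-O–Si bond and the two C–H bonds at pyrrolidine C3 and C4 are the last to be made or broken, so 19 goes back to 18 and then to 17. Only these changes are placed after the stereocentre exists, because neither touches a bond to it. The gain is an alkene that a metathesis can make. The demand is a reduction without a metal hydride (no alkene migration into C2, no cleavage of the benzylic C–N bond) and a fluoride source close to neutral.

**17 ⇒ 15 (through 16).** The C3=C4 bond of the pyrroline is cut. In 15 one alkene arm already hangs on nitrogen and the other on the stereocentre, so the ring needs no further carbon. The gain is an acyclic amine. The demand is that the amine does not bind ruthenium, which is met by cyclising 16, the salt of 15, and that 16 does not ionise before it cyclises.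

**15 ⇒ 11 + 12 + 13 (through 14).** The N–C2 and C2–C3 bonds at the stereocentre are cut together. The carbon is flanked by the 7-OH, the handle for boron-tethered delivery. The gain is three achiral pieces and no ring; the stereocentre becomes a matter of catalyst control. The demand is face selection by a chiral diol on boron and a substrate with only one phenol free to act as a boron ligand, which is why the precursor is 11 and not 10. Once formed, 15 must be handled cold and neutral.

**11 ⇒ 10 ⇒ 9.** The 4'-O–Si bond and then the C8–CHO bond are cut. C8 is the only unsubstituted carbon of ring A in 9 and lies ortho to the 7-OH, so a phenol-directed formylation has one site on that ring. Silylation is placed after formylation because the 7-OH is then flanked on both sides and hydrogen-bonded to the aldehyde, leaving the 4'-OH as the only accessible phenol. The gain is a flavone with no carbon at C8. The demand is that ring B is not formylated.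

**9 ⇒ 8.** Two O–isopropyl bonds and one O–benzyl bond are cut. The 5- and 7-oxygens must be masked differently from the 6-methyl ether and from the oxygen that closes ring C, and the masks should fall in one operation. The gain is a flavone without free phenols whose ring C regiochemistry is already fixed. The demand is a Lewis acid that cleaves secondary alkyl and benzyl ethers but not a methyl ether.

**8 ⇒ 7 ⇒ 5 + 6.** The O1–C2 bond and then the C2–C3 bond of ring C are cut. In 7 only one oxygen ortho to the ketone is free, so only the 6-methoxy pattern can form. The gain is that ring B arrives as 6, which is purchased, and ring A as 5. The demand is aroylation at carbon.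

**5 ⇒ 4.** The aryl–acetyl bond (C4a–C4 of the flavone) is cut. Because 4 is symmetric, both carbons ortho to its hydroxyl are equivalent and one ketone results. The demand is acylation without loss of the isopropyl ether next to the new carbonyl.

**4 ⇒ 2 (through 3) ⇒ 1.** The C–O bond para to the methoxy group and the two O–isopropyl bonds are cut. That carbon is meta to both ether oxygens, so electrophilic substitution attacks its neighbours instead; a sterically governed C–H borylation followed by oxidation reaches it. This is the reason for isopropyl and not benzyl ethers: a benzyl group would offer unhindered aryl C–H bonds of its own to the borylation catalyst. The gain is 1, which is purchased. The demand is exactly one unhindered aromatic C–H in 2.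

## Other disconnections considered

**Alternative 1:** The cut runs through ring A itself. Heating the siloxyalkyne tert-butyl (2R)-2-({[tri(propan-2-yl)silyl]oxy}ethynyl)pyrrolidine-1-carboxylate A2 with 3-ethoxy-4-methoxycyclobut-2-en-1-one A3 would form C7–C8, C8a–C4a and C6–C7. The cascade is a 4π ring opening to a vinylketene, [2+2] addition to the alkyne, a second 4π opening and a 6π closure. It would give the phenol tert-butyl (2R)-2-{4-ethoxy-2-hydroxy-3-methoxy-6-[tri(propan-2-yl)silyloxy]phenyl}pyrrolidine-1-carboxylate A1.

- In favour: the stereocentre comes from the chiral pool and travels as a carbamate that cannot ionise, so on stereochemical security this plan is the better of the two. The regiochemistry of the annulation is predictable, and the three oxygens of A1 are differentiated.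
- Against: neither A2 nor A3 is a catalogue compound. After the key step, rings C and B still have to be built at C4a of A1. The O-ethyl group must be cleaved and the carbamate exchanged for N-methyl in two steps, since hydride reduction of the carbamate is not compatible with the pyranone. All of this happens with the benzylic amine already present.
- Comparison: structurally it builds the most substituted ring last, where the chosen plan starts from a preformed arene. Mechanistically it needs no catalyst control, where the chosen plan depends on one. In step economy it should be clearly longer (about sixteen steps or more against eleven), and the same lability appears once the phenols are freed.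

**Alternative 2:** The cut is at pyrrolidine C2–C3 and C4–C5. The glycine-ester imine methyl N-{(E)-[2,4-bis(benzyloxy)-3-methoxy-6-(methoxymethoxy)phenyl]methylidene}glycinate A5, metalated by a monovalent copper catalyst made from Cu(MeCN)4PF6 and a chiral bisphosphine ligand, would add the dipolarophile (ethenesulfonyl)benzene A6 in a (3+2) cycloaddition. The product would be methyl (2S,4R,5S)-5-[2,4-bis(benzyloxy)-3-methoxy-6-(methoxymethoxy)phenyl]-4-(phenylsulfonyl)pyrrolidine-2-carboxylate A4, 2,5-cis and 4,5-trans.

- In favour: ring and stereocentre are made in one catalytic step through a well-understood transition state, and A6 is a cheap catalogue dipolarophile. All ring A oxygens are ethers at that stage, so no quinone methide channel exists; on this point the alternative is the better.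
- Against: the imine carbon of A5 is flanked by two ortho oxygens, so reactivity and selectivity of the hindered dipole are uncertain. A4 carries the sulfonyl group of A6 and an ester group, neither of which the target has; removing them (reductive desulfonylation, saponification and radical decarboxylation) and N-methylation would cost four to five steps. The flavone would then have to be assembled on a ring already bearing a basic amine, and the benzyl ethers removed next to a benzylic C–N bond.
- Comparison: structurally it closes the pyrrolidine early and the flavone late, the reverse of the chosen plan. Mechanistically both rely on a chiral catalyst, and the cycloaddition is arguably the better understood. In step economy it should be the longest of the four.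

**Alternative 3:** The cut is the N–C2 bond. A chiral phosphoric acid would protonate the alkene of benzyl {(3E)-4-[5,7-dihydroxy-2-(4-hydroxyphenyl)-6-methoxy-4-oxo-4H-chromen-8-yl]but-3-en-1-yl}carbamate A8 with the help of the 7-OH. The resulting ortho-quinone methide, ion-paired with the phosphate, would be captured by the carbamate nitrogen in a 5-exo closure to give benzyl (2R)-2-[5,7-dihydroxy-2-(4-hydroxyphenyl)-6-methoxy-4-oxo-4H-chromen-8-yl]pyrrolidine-1-carboxylate A7.

- In favour: it uses the same structural handle as the chosen plan but turns the quinone methide from a liability into the bond-forming intermediate. Ring and stereocentre are made together, and A7 is a carbamate, less prone to re-ionise than a tertiary amine; on product robustness it is the better. A8 should be reachable from 9 by C8 halogenation and cross-coupling, so the step count should be about equal to that of the chosen plan.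
- Against: ring A is a vinylogous acid, so protonation of its styrene to a quinone methide should be harder than for simple hydroxystyrenes. The addition is reversible under the same acid, which allows erosion of the enantiomeric ratio. The carbamate of A7 must later be removed (hydrogenolysis threatens the benzylic C–N bond) and the nitrogen methylated.
- Comparison: structurally it is the closest relative of the chosen plan. Mechanistically it rests on thinner precedent for this electron-poor phenol. In step economy it is the equal.

Key step: step 9

Assumption: the diol enantiomer is chosen to deliver the vinyl group to the face that gives the (R) centre.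

## Route

Step 1
Reactants: 1 2-methoxybenzene-1,3-diol
Product: 2 2-methoxy-1,3-di(propan-2-yloxy)benzene
Conditions: iPrBr (3 equiv), K2CO3 (3 equiv), DMF, 60 °C
Reagents that add atoms: 2-bromopropane, CC(C)Br
Why: Williamson ether synthesis on both phenols; isopropyl ethers carry no aryl C–H, withstand Lewis-acid acylation and strong base, and are later cleaved by BCl3 without loss of the methyl ether.

Step 2
Reactants: 2 2-methoxy-1,3-di(propan-2-yloxy)benzene
Product: 4 4-methoxy-3,5-di(propan-2-yloxy)phenol, via arylboronic pinacol ester 3 (not isolated)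
Conditions: B2pin2 (1.0 equiv), [Ir(OMe)(cod)]2 (1.5 mol %), 4,4'-di-tert-butyl-2,2'-bipyridine (3 mol %), THF, 80 °C; then Oxone (2KHSO5·KHSO4·K2SO4), acetone/H2O, 0 °C
Reagents that add atoms: potassium peroxymonosulfate, [K+].[O-]S(=O)(=O)OO
Why: Iridium-catalysed C–H borylation is governed by sterics, and the carbon para to the methoxy group is the only aromatic C–H of 2 without an ortho substituent; oxidation of the C–B bond in the same flask puts the hydroxyl on that carbon (one-pot borylation–oxidation of arenes to phenols).

Step 3
Reactants: 4 4-methoxy-3,5-di(propan-2-yloxy)phenol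
Product: 5 1-[6-hydroxy-3-methoxy-2,4-di(propan-2-yloxy)phenyl]ethan-1-one
Conditions: AcOH, BF3·OEt2 (3 equiv), 65 °C; then aq. NaOAc
Reagents that add atoms: acetic acid, CC(=O)O
Why: Friedel–Crafts ortho-acylation of a phenol with the BF3–acetic acid couple; the two carbons ortho to the hydroxyl are equivalent by symmetry, so only one ketone can form, and its chelated hydroxyl is the oxygen that will close ring C.

Step 4
Reactants: 5 1-[6-hydroxy-3-methoxy-2,4-di(propan-2-yloxy)phenyl]ethan-1-one; 6 4-(benzyloxy)benzoyl chloride
Product: 7 1-[4-(benzyloxy)phenyl]-3-[6-hydroxy-3-methoxy-2,4-di(propan-2-yloxy)phenyl]propane-1,3-dione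
Conditions: LiN(SiMe3)2 (3.3 equiv), THF, −78 → −10 °C; then 6, −78 °C → rt; aq. NH4Cl
Reagents that add atoms: none
Why: Claisen-type C-aroylation of the lithium phenolate–enolate of an ortho-hydroxyacetophenone, the one-flask form of the Baker–Venkataraman diketone synthesis; three equivalents of base keep phenol, enolate and product deprotonated so that acylation stops at the 1,3-diketone.

Step 5
Reactants: 7 1-[4-(benzyloxy)phenyl]-3-[6-hydroxy-3-methoxy-2,4-di(propan-2-yloxy)phenyl]propane-1,3-dione
Product: 8 2-[4-(benzyloxy)phenyl]-6-methoxy-5,7-di(propan-2-yloxy)-4H-chromen-4-one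
Conditions: p-TsOH·H2O (20 mol %), toluene, 90 °C, Dean–Stark
Reagents that add atoms: none
Why: Acid-catalysed cyclodehydration of an ortho-hydroxyaryl 1,3-diketone to a flavone; the only free phenol is the oxygen para to the methoxy group, so ring C can close only to the 6-methoxy isomer, and the anhydrous sulfonic acid leaves the three ethers in place.

Step 6
Reactants: 8 2-[4-(benzyloxy)phenyl]-6-methoxy-5,7-di(propan-2-yloxy)-4H-chromen-4-one
Product: 9 5,7-dihydroxy-2-(4-hydroxyphenyl)-6-methoxy-4H-chromen-4-one
Conditions: BCl3 (6 equiv), C6HMe5 (3 equiv), CH2Cl2, −78 → 0 °C; MeOH; aq. NaHCO3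
Reagents that add atoms: none
Why: Lewis-acid ether cleavage; BCl3 removes isopropyl and benzyl aryl ethers through cation-like departure of the alkyl group far faster than it attacks a methyl ether, and pentamethylbenzene traps the benzyl cation before it can alkylate C8.

Step 7
Reactants: 9 5,7-dihydroxy-2-(4-hydroxyphenyl)-6-methoxy-4H-chromen-4-one
Product: 10 5,7-dihydroxy-2-(4-hydroxyphenyl)-6-methoxy-4-oxo-4H-chromene-8-carbaldehyde
Conditions: (CH2)6N4 (1.5 equiv), CF3CO2H, 70 °C; then H2O, 60 °C
Reagents that add atoms: hexamethylenetetramine, C1N2CN3CN1CN(C2)C3; water, O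
Why: Duff formylation; the iminium ion from hexamethylenetetramine attacks ortho to a phenol, and C8 is the only unsubstituted carbon of ring A, activated by the 7-OH, the 5-OH and O1, while ring B is deactivated by conjugation with the pyranone; internal hydride transfer and hydrolysis give the aldehyde.

Step 8
Reactants: 10 5,7-dihydroxy-2-(4-hydroxyphenyl)-6-methoxy-4-oxo-4H-chromene-8-carbaldehyde
Product: 11 5,7-dihydroxy-6-methoxy-4-oxo-2-(4-{[tri(propan-2-yl)silyl]oxy}phenyl)-4H-chromene-8-carbaldehyde
Conditions: iPr3SiCl (1.1 equiv), imidazole (2.5 equiv), DMF, 0 °C → rt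
Reagents that add atoms: chlorotri(propan-2-yl)silane, CC(C)[Si](Cl)(C(C)C)C(C)C
Why: Imidazole-mediated O-silylation; the 4'-OH is the only phenol that is neither hydrogen-bonded to a carbonyl nor flanked by two substituents, so the bulky silyl chloride should take it alone, which removes the one remote phenol that could act as an achiral ligand on boron and makes the aldehyde soluble in toluene.

Step 9
Reactants: 11 5,7-dihydroxy-6-methoxy-4-oxo-2-(4-{[tri(propan-2-yl)silyl]oxy}phenyl)-4H-chromene-8-carbaldehyde; 12 N-methylprop-2-en-1-amine; 13 dibutyl ethenylboronate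
Product: 15 5,7-dihydroxy-6-methoxy-8-{(1R)-1-[methyl(prop-2-en-1-yl)amino]prop-2-en-1-yl}-2-(4-{[tri(propan-2-yl)silyl]oxy}phenyl)-4H-chromen-4-one, via iminium phenolate 14 (not isolated)
Conditions: 12 (1.3 equiv), 13 (2.0 equiv), 3,3'-dibromo-1,1'-bi-2-naphthol (20 mol %, whichever enantiomer leads to 15), 4 Å molecular sieves, toluene, 0 °C; pH 7 buffer, 0 °C
Reagents that add atoms: none
Why: Amine 12 condenses with the aldehyde of 11, and the acidic 7-OH turns the adduct into the iminium phenolate 14. Boronate 13 exchanges its butoxy groups for the binaphthol, and the resulting, more Lewis-acidic dioxaborepine binds the 7-phenolate oxygen to give a tetracoordinate boronate. The vinyl group then migrates from boron to the iminium carbon through a six-membered array (B, O7, C7, C8, iminium carbon, vinyl carbon), which makes the N–C2 and C2–C3 bonds of the future pyrrolidine at one carbon, and alcoholysis frees the diol for the next turnover. The closest known reaction is the biaryl-diol-catalysed Petasis borono-Mannich reaction of salicylaldehydes with secondary amines and dialkyl alkenylboronates. No ring is closed. The new stereocentre is under catalyst control: the C2-symmetric dibromobinaphtholate on boron leaves one face of the iminium, held in the plane of ring A by the O7–B tether, open to the vinyl group, and the diol is used as the enantiomer that gives (R). The step needs O7 to be the only phenol that binds boron, and the substrate secures this: the 5-OH is locked in its hydrogen bond to the C4 carbonyl and lies para to C8, the 4'-oxygen is silylated, and C8 is the only position of ring A that could carry the aldehyde. Intramolecular delivery also keeps the vinyl group away from the pyranone enone, and low temperature with a neutral work-up keeps 15 from losing its amine through the ortho-quinone methide.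

Step 10
Reactants: 15 5,7-dihydroxy-6-methoxy-8-{(1R)-1-[methyl(prop-2-en-1-yl)amino]prop-2-en-1-yl}-2-(4-{[tri(propan-2-yl)silyl]oxy}phenyl)-4H-chromen-4-one
Product: 17 5,7-dihydroxy-6-methoxy-8-[(2R)-1-methyl-2,5-dihydro-1H-pyrrol-2-yl]-2-(4-{[tri(propan-2-yl)silyl]oxy}phenyl)-4H-chromen-4-one, via ammonium tosylate 16 (not isolated)
Conditions: p-TsOH·H2O (1.05 equiv), CH2Cl2, 0 °C; second-generation Grubbs catalyst RuCl2(=CHPh)(H2IMes)(PCy3) (5 mol %), CH2Cl2 (0.01 M), 35 °C, argon purge; cold aq. NaHCO3
Reagents that add atoms: none
Why: Ring-closing metathesis of a diallylamine as its ammonium salt; protonation keeps the nitrogen off ruthenium, closure to the five-membered ring is fast, loss of ethene drives it, and no bond to the stereocentre is made or broken, so the (R) configuration is carried over.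

Step 11
Reactants: 17 5,7-dihydroxy-6-methoxy-8-[(2R)-1-methyl-2,5-dihydro-1H-pyrrol-2-yl]-2-(4-{[tri(propan-2-yl)silyl]oxy}phenyl)-4H-chromen-4-one
Product: 19 5,7-dihydroxy-2-(4-hydroxyphenyl)-6-methoxy-8-[(2R)-1-methylpyrrolidin-2-yl]-4H-chromen-4-one, via silyl ether 18 (not isolated)
Conditions: KO2CN=NCO2K (8 equiv), AcOH (16 equiv), MeOH, 0 → 10 °C; then KHF2 (3 equiv), MeOH, rt; pH 7 buffer
Reagents that add atoms: none
Why: Diimide, released from the azodicarboxylate by acetic acid, transfers two hydrogens in a concerted syn fashion to the unpolarised cis alkene and involves no metal hydride, so it can neither move the alkene into C2 nor cleave the benzylic C–N bond, and it leaves the conjugated C2=C3 of ring C alone; KHF2 in methanol then cleaves the aryl silyl ether under weakly acidic conditions, and the stereocentre is not touched in either operation.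

## Compound list

1 | 2-methoxybenzene-1,3-diol | COc1c(O)cccc1O | starting material
2 | 2-methoxy-1,3-di(propan-2-yloxy)benzene | COc1c(OC(C)C)cccc1OC(C)C | intermediate
3 | 2-[4-methoxy-3,5-di(propan-2-yloxy)phenyl]-4,4,5,5-tetramethyl-1,3,2-dioxaborolane | COc1c(OC(C)C)cc(cc1OC(C)C)B1OC(C)(C)C(C)(C)O1 | intermediate (not isolated)
4 | 4-methoxy-3,5-di(propan-2-yloxy)phenol | COc1c(OC(C)C)cc(O)cc1OC(C)C | intermediate
5 | 1-[6-hydroxy-3-methoxy-2,4-di(propan-2-yloxy)phenyl]ethan-1-one | CC(=O)c1c(O)cc(OC(C)C)c(OC)c1OC(C)C | intermediate
6 | 4-(benzyloxy)benzoyl chloride | O=C(Cl)c1ccc(OCc2ccccc2)cc1 | starting material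
7 | 1-[4-(benzyloxy)phenyl]-3-[6-hydroxy-3-methoxy-2,4-di(propan-2-yloxy)phenyl]propane-1,3-dione | O=C(CC(=O)c1c(O)cc(OC(C)C)c(OC)c1OC(C)C)c1ccc(OCc2ccccc2)cc1 | intermediate
8 | 2-[4-(benzyloxy)phenyl]-6-methoxy-5,7-di(propan-2-yloxy)-4H-chromen-4-one | COc1c(OC(C)C)cc2oc(-c3ccc(OCc4ccccc4)cc3)cc(=O)c2c1OC(C)C | intermediate
9 | 5,7-dihydroxy-2-(4-hydroxyphenyl)-6-methoxy-4H-chromen-4-one | COc1c(O)cc2oc(-c3ccc(O)cc3)cc(=O)c2c1O | intermediate
10 | 5,7-dihydroxy-2-(4-hydroxyphenyl)-6-methoxy-4-oxo-4H-chromene-8-carbaldehyde | COc1c(O)c(C=O)c2oc(-c3ccc(O)cc3)cc(=O)c2c1O | intermediate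
11 | 5,7-dihydroxy-6-methoxy-4-oxo-2-(4-{[tri(propan-2-yl)silyl]oxy}phenyl)-4H-chromene-8-carbaldehyde | COc1c(O)c(C=O)c2oc(-c3ccc(O[Si](C(C)C)(C(C)C)C(C)C)cc3)cc(=O)c2c1O | intermediate
12 | N-methylprop-2-en-1-amine | CNCC=C | starting material
13 | dibutyl ethenylboronate | C=CB(OCCCC)OCCCC | starting material
14 | 5-hydroxy-6-methoxy-8-{[methyl(prop-2-en-1-yl)iminio]methyl}-4-oxo-2-(4-{[tri(propan-2-yl)silyl]oxy}phenyl)-4H-chromen-7-olate | COc1c([O-])c(C=[N+](C)CC=C)c2oc(-c3ccc(O[Si](C(C)C)(C(C)C)C(C)C)cc3)cc(=O)c2c1O | intermediate (not isolated)
15 | 5,7-dihydroxy-6-methoxy-8-{(1R)-1-[methyl(prop-2-en-1-yl)amino]prop-2-en-1-yl}-2-(4-{[tri(propan-2-yl)silyl]oxy}phenyl)-4H-chromen-4-one | COc1c(O)c([C@H](N(C)CC=C)C=C)c2oc(-c3ccc(O[Si](C(C)C)(C(C)C)C(C)C)cc3)cc(=O)c2c1O | intermediate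
16 | (1R)-1-[5,7-dihydroxy-6-methoxy-4-oxo-2-(4-{[tri(propan-2-yl)silyl]oxy}phenyl)-4H-chromen-8-yl]-N-methyl-N-(prop-2-en-1-yl)prop-2-en-1-aminium 4-methylbenzenesulfonate | COc1c(O)c([C@H]([NH+](C)CC=C)C=C)c2oc(-c3ccc(O[Si](C(C)C)(C(C)C)C(C)C)cc3)cc(=O)c2c1O.Cc1ccc(cc1)S(=O)(=O)[O-] | intermediate (not isolated)
17 | 5,7-dihydroxy-6-methoxy-8-[(2R)-1-methyl-2,5-dihydro-1H-pyrrol-2-yl]-2-(4-{[tri(propan-2-yl)silyl]oxy}phenyl)-4H-chromen-4-one | COc1c(O)c([C@H]2C=CCN2C)c2oc(-c3ccc(O[Si](C(C)C)(C(C)C)C(C)C)cc3)cc(=O)c2c1O | intermediate
18 | 5,7-dihydroxy-6-methoxy-8-[(2R)-1-methylpyrrolidin-2-yl]-2-(4-{[tri(propan-2-yl)silyl]oxy}phenyl)-4H-chromen-4-one | COc1c(O)c([C@H]2CCCN2C)c2oc(-c3ccc(O[Si](C(C)C)(C(C)C)C(C)C)cc3)cc(=O)c2c1O | intermediate (not isolated)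
19 | 5,7-dihydroxy-2-(4-hydroxyphenyl)-6-methoxy-8-[(2R)-1-methylpyrrolidin-2-yl]-4H-chromen-4-one | COc1c(O)c([C@H]2CCCN2C)c2oc(-c3ccc(O)cc3)cc(=O)c2c1O | target

## Step count and least certain steps

Total step count: 11. Longest linear sequence: 11 steps (1 to 19); 6, 12 and 13 are purchased.

**Step 9 (key step).** The most likely failure is poor facial selectivity. The acidic 7-phenolate can bind the achiral boronate 13 directly, and the 5-OH/C4 carbonyl pair can chelate boron, so a diol-free pathway may compete with the catalysed one. Loss of the amine from the product through ionisation is the second concern. Fallback: stereocontrol is moved from catalysis to resolution. From 11, 12 and 13, the three-component reaction is run without the diol (CH2Cl2/1,1,1,3,3,3-hexafluoropropan-2-ol, rt) to give racemic 5,7-dihydroxy-6-methoxy-8-{1-[methyl(prop-2-en-1-yl)amino]prop-2-en-1-yl}-2-(4-{[tri(propan-2-yl)silyl]oxy}phenyl)-4H-chromen-4-one F1. This is separated on a chiral stationary phase (amylose tris(3,5-dimethylphenylcarbamate), heptane/propan-2-ol with diethylamine, 5 °C) into 15 and its (1S)-enantiomer, 5,7-dihydroxy-6-methoxy-8-{(1S)-1-[methyl(prop-2-en-1-yl)amino]prop-2-en-1-yl}-2-(4-{[tri(propan-2-yl)silyl]oxy}phenyl)-4H-chromen-4-one F2. The route is rejoined at 15.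

**Step 10.** The ammonium salt 16 may ionise at the benzylic, allylic C–N bond (loss of the amine, then 6π closure of the vinyl quinone methide to a 2H-chromene) faster than it cyclises, or incomplete protonation may stall the catalyst. Fallback: the phenol that drives ionisation is masked before ring closure. From 15, acetylation (Ac2O, Et3N, cat. 4-(dimethylamino)pyridine, CH2Cl2, −20 °C) gives 5-hydroxy-6-methoxy-8-{(1R)-1-[methyl(prop-2-en-1-yl)amino]prop-2-en-1-yl}-4-oxo-2-(4-{[tri(propan-2-yl)silyl]oxy}phenyl)-4H-chromen-7-yl acetate F3. Metathesis of its tosylate salt under the conditions of step 10 gives 5-hydroxy-6-methoxy-8-[(2R)-1-methyl-2,5-dihydro-1H-pyrrol-2-yl]-4-oxo-2-(4-{[tri(propan-2-yl)silyl]oxy}phenyl)-4H-chromen-7-yl acetate F4. Ammonia in methanol at 0 °C removes the acetate and returns the route to 17.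

**Step 11.** Configurational purity may erode through reversible opening of the ortho-hydroxybenzylic C2–N bond in the acidic methanol, and the 2-aryl-3-pyrroline may be dehydrogenated to the pyrrole before diimide consumes it. Fallback: the hydrogen-transfer reagent is replaced by homogeneous catalytic hydrogenation and the two operations are separated. From 17, H2 (1 atm) with RhCl(PPh3)3 in benzene/ethanol at rt gives 18, which is isolated. Its silyl ether is then cleaved with Bu4NF/AcOH (1:1) in THF at −20 °C to reach 19. No new compound is involved.

**Step 7.** Formylation may be incomplete or may spill over to C3' of ring B, and the triphenol may degrade in hot trifluoroacetic acid. Fallback: direct C–H formylation is replaced by halogenation and carbonylation. From 9, N-iodosuccinimide in DMF at 0 °C gives 5,7-dihydroxy-2-(4-hydroxyphenyl)-8-iodo-6-methoxy-4H-chromen-4-one F5. Palladium-catalysed reductive carbonylation (Pd(OAc)2, 1,3-bis(diphenylphosphino)propane, CO (1 atm), Et3SiH, Na2CO3, DMF, 80 °C) then gives 10.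

**Step 3.** The isopropyl ether next to the new ketone may be lost by chelation-assisted cleavage under BF3 at 65 °C, which would remove the distinction between the two ortho oxygens. Fallback: the Lewis-acid acylation is replaced by directed metalation. From 4, MOMCl and iPr2NEt give 2-methoxy-5-(methoxymethoxy)-1,3-di(propan-2-yloxy)benzene F6. Lithiation between the two flanking oxygens (n-BuLi, THF, 0 °C) and quenching with N-methoxy-N-methylacetamide give 1-[3-methoxy-6-(methoxymethoxy)-2,4-di(propan-2-yloxy)phenyl]ethan-1-one F7. HCl in methanol at 40 °C returns the route to 5.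

## Further compounds

F1 | step 9 | 5,7-dihydroxy-6-methoxy-8-{1-[methyl(prop-2-en-1-yl)amino]prop-2-en-1-yl}-2-(4-{[tri(propan-2-yl)silyl]oxy}phenyl)-4H-chromen-4-one (racemic) | COc1c(O)c(C(N(C)CC=C)C=C)c2oc(-c3ccc(O[Si](C(C)C)(C(C)C)C(C)C)cc3)cc(=O)c2c1O
F2 | step 9 | 5,7-dihydroxy-6-methoxy-8-{(1S)-1-[methyl(prop-2-en-1-yl)amino]prop-2-en-1-yl}-2-(4-{[tri(propan-2-yl)silyl]oxy}phenyl)-4H-chromen-4-one | COc1c(O)c([C@@H](N(C)CC=C)C=C)c2oc(-c3ccc(O[Si](C(C)C)(C(C)C)C(C)C)cc3)cc(=O)c2c1O
F3 | step 10 | 5-hydroxy-6-methoxy-8-{(1R)-1-[methyl(prop-2-en-1-yl)amino]prop-2-en-1-yl}-4-oxo-2-(4-{[tri(propan-2-yl)silyl]oxy}phenyl)-4H-chromen-7-yl acetate | COc1c(OC(C)=O)c([C@H](N(C)CC=C)C=C)c2oc(-c3ccc(O[Si](C(C)C)(C(C)C)C(C)C)cc3)cc(=O)c2c1O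
F4 | step 10 | 5-hydroxy-6-methoxy-8-[(2R)-1-methyl-2,5-dihydro-1H-pyrrol-2-yl]-4-oxo-2-(4-{[tri(propan-2-yl)silyl]oxy}phenyl)-4H-chromen-7-yl acetate | COc1c(OC(C)=O)c([C@H]2C=CCN2C)c2oc(-c3ccc(O[Si](C(C)C)(C(C)C)C(C)C)cc3)cc(=O)c2c1O
F0 | step 11 | none | none
F5 | step 7 | 5,7-dihydroxy-2-(4-hydroxyphenyl)-8-iodo-6-methoxy-4H-chromen-4-one | COc1c(O)c(I)c2oc(-c3ccc(O)cc3)cc(=O)c2c1O
F6 | step 3 | 2-methoxy-5-(methoxymethoxy)-1,3-di(propan-2-yloxy)benzene | COCOc1cc(OC(C)C)c(OC)c(OC(C)C)c1
F7 | step 3 | 1-[3-methoxy-6-(methoxymethoxy)-2,4-di(propan-2-yloxy)phenyl]ethan-1-one | CC(=O)c1c(OCOC)cc(OC(C)C)c(OC)c1OC(C)C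
A1 | alternative 1 | tert-butyl (2R)-2-{4-ethoxy-2-hydroxy-3-methoxy-6-[tri(propan-2-yl)silyloxy]phenyl}pyrrolidine-1-carboxylate | CCOc1cc(O[Si](C(C)C)(C(C)C)C(C)C)c([C@H]2CCCN2C(=O)OC(C)(C)C)c(O)c1OC
A2 | alternative 1 | tert-butyl (2R)-2-({[tri(propan-2-yl)silyl]oxy}ethynyl)pyrrolidine-1-carboxylate | CC(C)[Si](C(C)C)(C(C)C)OC#C[C@H]1CCCN1C(=O)OC(C)(C)C
A3 | alternative 1 | 3-ethoxy-4-methoxycyclobut-2-en-1-one | CCOC1=CC(=O)C1OC
A4 | alternative 2 | methyl (2S,4R,5S)-5-[2,4-bis(benzyloxy)-3-methoxy-6-(methoxymethoxy)phenyl]-4-(phenylsulfonyl)pyrrolidine-2-carboxylate | COc1c(OCc2ccccc2)cc(OCOC)c([C@H]2[C@H](S(=O)(=O)c3ccccc3)C[C@@H](C(=O)OC)N2)c1OCc1ccccc1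
A5 | alternative 2 | methyl N-{(E)-[2,4-bis(benzyloxy)-3-methoxy-6-(methoxymethoxy)phenyl]methylidene}glycinate | COC(=O)C/N=C/c1c(OCOC)cc(OCc2ccccc2)c(OC)c1OCc1ccccc1
A6 | alternative 2 | (ethenesulfonyl)benzene | C=CS(=O)(=O)c1ccccc1
A7 | alternative 3 | benzyl (2R)-2-[5,7-dihydroxy-2-(4-hydroxyphenyl)-6-methoxy-4-oxo-4H-chromen-8-yl]pyrrolidine-1-carboxylate | COc1c(O)c([C@H]2CCCN2C(=O)OCc2ccccc2)c2oc(-c3ccc(O)cc3)cc(=O)c2c1O
A8 | alternative 3 | benzyl {(3E)-4-[5,7-dihydroxy-2-(4-hydroxyphenyl)-6-methoxy-4-oxo-4H-chromen-8-yl]but-3-en-1-yl}carbamate | COc1c(O)c(/C=C/CCNC(=O)OCc2ccccc2)c2oc(-c3ccc(O)cc3)cc(=O)c2c1O
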